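**Assumption:** pseudoaspidin has no stereocentre (the SMILES carries no stereodescriptors), so there is no enantiomer to control; the route delivers the given constitution.

## Retrosynthetic overview

1. Pseudoaspidin 11 ⇒ two molecules of formyl ketone 8: one CHO carbon becomes the CH2 bridge, the other is extruded (reductive deformylative homodimerisation, new).
2. 8 ⇒ aldehyde 6 + butanoyl chloride 7 (Friedel–Crafts at the single free ring C–H).
3. 6 ⇒ aldehyde 4: the key ArO–CH3 bond. The formyl group sits on the future bridge carbon, ties up its two flanking OH by chelation and leaves the para-OH (next to the C-methyl) as the one that is methylated.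
4. 4 ⇒ 2-methylphloroglucinol 1 (Vilsmeier formylation; the two free ring positions are equivalent).
5. No ring is built; both benzene rings are carried in from 1.

## Route

**Step 1**
Reactants: 1 2-methylphloroglucinol (2-methylbenzene-1,3,5-triol); 2 (chloromethylene)dimethyliminium chloride (Vilsmeier reagent)
Product: 4 2,4,6-trihydroxy-3-methylbenzaldehyde, via aryl iminium chloride 3 (not isolated)
Conditions: 2 (1.2 equiv), MeCN, 0 °C → rt, 2 h; then H2O, 60 °C, 1 h
Reagents that add atoms: (chloromethylene)dimethyliminium chloride (C[N+](C)=CCl.[Cl-]); water (O)
Why: Vilsmeier–Haack formylation, in which the two free ring positions of 1 are equivalent and the iminium group of 3 deactivates the ring against a second attack, so a single mono-aldehyde results.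

**Step 2**
Reactants: 4 2,4,6-trihydroxy-3-methylbenzaldehyde; 5 dimethyl sulfate
Product: 6 2,6-dihydroxy-4-methoxy-3-methylbenzaldehyde
Conditions: Me2SO4 (1.0 equiv), K2CO3 (1.0 equiv), acetone, rt, 16 h
Reagents that add atoms: dimethyl sulfate (COS(=O)(=O)OC)
Why: Williamson O-methylation of the monoanion, where the OH para to CHO is the most acidic and is not chelated while both ortho-OH are held back by O–H···O=C chelation, so the methoxy group lands next to the C-methyl and para to the future bridge carbon (the usual para-selective mono-methylation of 2,4,6-trihydroxyaryl carbonyl compounds).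

**Step 3**
Reactants: 6 2,6-dihydroxy-4-methoxy-3-methylbenzaldehyde; 7 butanoyl chloride
Product: 8 3-butanoyl-2,6-dihydroxy-4-methoxy-5-methylbenzaldehyde
Conditions: PrCOCl (1.2 equiv), AlCl3 (3.5 equiv), PhNO2, 0 °C → rt, 6 h; ice/1 M HCl
Reagents that add atoms: butanoyl chloride (CCCC(=O)Cl)
Why: Friedel–Crafts acylation at the only remaining ring C–H, which is ortho/para to all three oxygens and only meta to CHO, so the regiochemistry is forced; the temperature is kept at or below rt to spare the new ortho-methoxy ketone from AlCl3 demethylation.

**Step 4**
Reactants: 8 3-butanoyl-2,6-dihydroxy-4-methoxy-5-methylbenzaldehyde (two molecules)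
Product: 11 pseudoaspidin, via salicyl alcohol 9 (not isolated), via o-quinone methide 10 (not isolated)
Conditions: NaBH4 (0.4 equiv), THF–MeOH 5:1, −20 °C, 30 min; acetone (quench); then AcOH–H2O (pH ≈ 4), 50 °C, N2 sparge, 4 h
Reagents that add atoms: none
Why: Proposed new method: reductive deformylative homodimerisation — hydride reduces the aldehyde (the chelated, di-ortho-substituted ketone is much slower) to salicyl alcohol 9, mild acid ionises 9 to o-quinone methide 10, 10 attacks a second molecule of 9 at its most nucleophilic ring carbon (the one carrying CH2OH, flanked by two OH and para to OMe), and the ipso adduct rearomatises by retro-hydroxymethylation with loss of formaldehyde, all other ring positions being blocked so that only the symmetrical CH2 bridge can persist; closest known reaction types are the phenol–formaldehyde (Lederer–Manasse) condensation of hydroxymethylphenols to methylenebisphenols with release of formaldehyde, the formaldehyde dimerisation of acylphloroglucinols through o-quinone methides, and the borohydride reduction of formylphloroglucinols through the same o-quinone methides; no stereocentre is formed.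

## Compound list

1 | 2-methylbenzene-1,3,5-triol (2-methylphloroglucinol) | Cc1c(O)cc(O)cc1O | starting material
2 | (chloromethylene)dimethyliminium chloride (Vilsmeier reagent) | C[N+](C)=CCl.[Cl-] | starting material
3 | N-methyl-N-[(2,4,6-trihydroxy-3-methylphenyl)methylidene]methanaminium chloride | C[N+](C)=Cc1c(O)cc(O)c(C)c1O.[Cl-] | intermediate
4 | 2,4,6-trihydroxy-3-methylbenzaldehyde | O=Cc1c(O)cc(O)c(C)c1O | intermediate
5 | dimethyl sulfate | COS(=O)(=O)OC | starting material
6 | 2,6-dihydroxy-4-methoxy-3-methylbenzaldehyde | O=Cc1c(O)cc(OC)c(C)c1O | intermediate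
7 | butanoyl chloride | CCCC(=O)Cl | starting material
8 | 3-butanoyl-2,6-dihydroxy-4-methoxy-5-methylbenzaldehyde | CCCC(=O)c1c(O)c(C=O)c(O)c(C)c1OC | intermediate
9 | 1-[2,4-dihydroxy-3-(hydroxymethyl)-6-methoxy-5-methylphenyl]butan-1-one | CCCC(=O)c1c(O)c(CO)c(O)c(C)c1OC | intermediate
10 | 4-butanoyl-3-hydroxy-5-methoxy-6-methyl-2-methylidenecyclohexa-3,5-dien-1-one | C=C1C(=O)C(C)=C(OC)C(C(=O)CCC)=C1O | intermediate
11 | pseudoaspidin, bis(3-butanoyl-2,6-dihydroxy-4-methoxy-5-methylphenyl)methane | CCCC(=O)c1c(O)c(Cc2c(O)c(C)c(OC)c(C(=O)CCC)c2O)c(O)c(C)c1OC | target

## Step count and risks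

Total steps: 4. Longest linear sequence: 4 (1 → 4 → 6 → 8 → 11).

The step most likely to fail is step 4, the proposed new transformation. The o-quinone methide could be reduced on to the C-methyl compound if borohydride survives the quench, the ketone could be touched, or ipso substitution could lose out to ether and oligomer formation. The fallback uses known chemistry, sets out from 8 and comes back at 11. Lindgren–Pinnick oxidation of 8 (NaClO2, NaH2PO4, 2-methyl-2-butene, t-BuOH–H2O, 0 °C → rt) gives 3-butanoyl-2,6-dihydroxy-4-methoxy-5-methylbenzoic acid F1. Heating it in wet DMSO at 90 °C decarboxylates it, as is usual for 2,6-dihydroxybenzoic acids, to pseudoaspidinol, 1-(4,6-dihydroxy-2-methoxy-3-methylphenyl)butan-1-one F2. This has a single free ring position and is condensed with 0.5 equiv of aqueous formaldehyde in 1% aqueous KOH at rt to give 11, the classical formaldehyde dimerisation of acylphloroglucinols.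

Second is step 3. AlCl3 may cleave the methoxy group once it is ortho to the new ketone, or the Lewis-acid-activated aldehyde may react with the arene. The fallback changes the reaction class from acylium chemistry to imidoylation followed by hydrolysis; it sets out from 6 and comes back at 8. Houben–Hoesch reaction of 6 with butyronitrile (ZnCl2, HCl gas, Et2O, 0 °C) precipitates 1-(3-formyl-2,4-dihydroxy-6-methoxy-5-methylphenyl)butan-1-iminium chloride F3, which is hydrolysed in water at 80 °C to 8. No strong Lewis acid or acyl chloride is present, so the ether-cleavage pathway is removed.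

Third is step 2. Over-methylation or partial methylation of the less hindered ortho-OH would erode the yield of 6. The fallback replaces selective C–O formation by selective C–O cleavage; it sets out from 4 and comes back at 6. Exhaustive methylation (excess Me2SO4, K2CO3, acetone, reflux) gives 2,4,6-trimethoxy-3-methylbenzaldehyde F4. BBr3 (2.2 equiv, CH2Cl2, −78 → 0 °C) then removes only the two methyl groups ortho to the aldehyde through boron chelation to the carbonyl and leaves the para-methoxy group, giving 6.

## Further compounds

F1 | step 4 | 3-butanoyl-2,6-dihydroxy-4-methoxy-5-methylbenzoic acid | CCCC(=O)c1c(O)c(C(=O)O)c(O)c(C)c1OC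
F2 | step 4 | 1-(4,6-dihydroxy-2-methoxy-3-methylphenyl)butan-1-one (pseudoaspidinol) | CCCC(=O)c1c(O)cc(O)c(C)c1OC
F3 | step 3 | 1-(3-formyl-2,4-dihydroxy-6-methoxy-5-methylphenyl)butan-1-iminium chloride | CCCC(=[NH2+])c1c(O)c(C=O)c(O)c(C)c1OC.[Cl-]
F4 | step 2 | 2,4,6-trimethoxy-3-methylbenzaldehyde | COc1cc(OC)c(C=O)c(OC)c1C
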